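The route rests on cutting the C2–C1' bond between ring A of the naphthazarin and the side chain. C1', the only stereocentre, carries the acyloxy group and the ring and is at the aldehyde oxidation level, so a racemic 1-chloroalkyl ester (aldehyde plus acyl chloride) can serve as its precursor. A nickel/chiral bis(oxazoline) reductive coupling of this chloride with 2-iodo-1,4,5,8-tetrakis(methoxymethoxy)naphthalene should forge C2–C1' and set the 1R configuration in one operation, with the 3,4-dimethylpent-3-enoate ester already installed. Oxidation of one ring and loss of two acetals then unveil the naphthazarin.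

Key step: step 9

Remarks on the chemistry (assumptions and design choices)
- Ring A is the ring that carries the side chain (C1–C4) and ring B is the other ring (C5–C8). The 5,8-dihydroxy-1,4-dione and 1,4-dihydroxy-5,8-dione forms of a naphthazarin are tautomers in rapid equilibrium and are treated as one compound.
- Structure check: C1' is R in the target and in the coupling product (O > ring carbon > CH2 > H). The structures of the key-step precursors and product are used as drawn.
- The tetrasubstituted alkene of the acyl part adds HCl and lactonises easily, so the acid chloride is made without HCl, from the sodium carboxylate.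
- The coupling is run without silyl chloride or iodide additives, which would attack the four acetals and the chloro ester.
- The acid is built from 2-bromo-3-methylbut-2-ene and oxirane, which fixes the alkene position without a base-mediated nitrile hydrolysis.
- Step 10 is written for the ring B quinone, the isomer expected for a 1'-acyloxy substrate. Oxidation of ring A instead would cost nothing, because step 11 unmasks the same naphthazarin from a quinone on either ring.

Step 1
Reactants: 1 naphthazarin (5,8-dihydroxynaphthalene-1,4-dione)
Product: 2 leuconaphthazarin (5,8-dihydroxy-2,3-dihydronaphthalene-1,4-dione tautomer)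
Conditions: Na2S2O4, H2O/EtOAc, rt, under Ar
Reagents that add atoms: none
Why: Dithionite reduction of a quinone to its hydroquinone, which settles as the known, isolable diketo tautomer.

Step 2
Reactants: 2 leuconaphthazarin
Product: 3 1,4,5,8-tetrakis(methoxymethoxy)naphthalene
Conditions: NaH (excess), MOMCl, DMF, 0 °C → rt, under Ar
Reagents that add atoms: chloromethyl methyl ether, COCCl
Why: Excess NaH converts the dione into the aromatic tetra-naphtholate (two phenol deprotonations, two enolisations), and the hard electrophile alkylates on oxygen (Williamson ether synthesis).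

Step 3
Reactants: 3 1,4,5,8-tetrakis(methoxymethoxy)naphthalene
Product: 5 2-iodo-1,4,5,8-tetrakis(methoxymethoxy)naphthalene, via 2-lithio-1,4,5,8-tetrakis(methoxymethoxy)naphthalene 4 (not isolated)
Conditions: n-BuLi (1.1 equiv), TMEDA, THF, −78 → 0 °C; then I2, THF, −78 °C
Reagents that add atoms: iodine, II
Why: Directed ortho-metalation by the methoxymethoxy groups, with all four ring C–H positions equivalent by symmetry, so one equivalent of base should give one aryllithium, which iodine traps.

Step 4
Reactants: 6 4-methylpent-3-en-1-ol
Product: 7 4-methylpent-3-enal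
Conditions: Dess–Martin periodinane, NaHCO3, CH2Cl2, 0 °C → rt; used at once as a solution
Reagents that add atoms: none
Why: Dess–Martin oxidation under buffered, non-basic conditions should give the β,γ-unsaturated aldehyde without moving the alkene into conjugation.

Step 5
Reactants: 8 2-bromo-3-methylbut-2-ene; 9 oxirane
Product: 11 3,4-dimethylpent-3-en-1-ol, via (3-methylbut-2-en-2-yl)magnesium bromide 10 (not isolated)
Conditions: Mg, THF, reflux; then CuI (5 mol %), oxirane, THF, −30 → 0 °C; aq. NH4Cl
Reagents that add atoms: none
Why: Copper-catalysed opening of an epoxide by an alkenyl Grignard reagent adds the hydroxyethyl unit at the vinyl carbon, the tetrasubstituted alkene being fixed by the starting bromide.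

Step 6
Reactants: 11 3,4-dimethylpent-3-en-1-ol
Product: 12 3,4-dimethylpent-3-enoic acid
Conditions: TEMPO (cat.), PhI(OAc)2 (2.2 equiv), MeCN/H2O, rt
Reagents that add atoms: water, O
Why: TEMPO/PhI(OAc)2 oxidation of a primary alcohol to the acid through the aldehyde hydrate, under near-neutral conditions that should keep the acid-labile β,γ-alkene from lactonising or migrating.

Step 7
Reactants: 12 3,4-dimethylpent-3-enoic acid
Product: 14 3,4-dimethylpent-3-enoyl chloride, via sodium 3,4-dimethylpent-3-enoate 13 (not isolated)
Conditions: NaH (1.0 equiv), THF/hexane, 0 °C; then (COCl)2, DMF (cat.), 0 °C → rt; filtered and concentrated cold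
Reagents that add atoms: oxalyl chloride, ClC(=O)C(Cl)=O
Why: Acid chloride formation from the sodium carboxylate and oxalyl chloride gives only NaCl, CO and CO2 beside the product, so no HCl is present to add across the tetrasubstituted alkene or close the γ-lactone.

Step 8
Reactants: 7 4-methylpent-3-enal; 14 3,4-dimethylpent-3-enoyl chloride
Product: 15 racemic 1-chloro-4-methylpent-3-en-1-yl 3,4-dimethylpent-3-enoate
Conditions: ZnCl2 (2 mol %), CH2Cl2, −20 → 0 °C; filtered through a short plug and used fresh
Reagents that add atoms: none
Why: Lewis-acid-catalysed 1,2-addition of an acyl chloride across an aldehyde carbonyl gives the 1-chloroalkyl ester; low temperature and a small ZnCl2 loading limit Prins-type side reactions, and the new centre is left racemic because step 9 is stereoconvergent.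

Step 9
Reactants: 15 racemic 1-chloro-4-methylpent-3-en-1-yl 3,4-dimethylpent-3-enoate (excess); 5 2-iodo-1,4,5,8-tetrakis(methoxymethoxy)naphthalene
Product: 16 (1R)-1-[1,4,5,8-tetrakis(methoxymethoxy)naphthalen-2-yl]-4-methylpent-3-en-1-yl 3,4-dimethylpent-3-enoate
Conditions: NiBr2(dme) (10 mol %), one enantiomer of 2,2'-(propane-2,2-diyl)bis(4-phenyl-4,5-dihydro-1,3-oxazole) (12 mol %), Mn powder (3 equiv, acid-washed), DMA/THF, 0 °C
Reagents that add atoms: none
Why: Zerovalent nickel carrying the chiral bis(oxazoline) inserts into the C2–I bond of 5, while monovalent nickel abstracts chlorine from either enantiomer of 15 to give a planar α-acyloxyalkyl radical at C1', which erases the configuration of the racemate; capture of this radical by the chiral arylnickel species and reductive elimination from trivalent nickel form C2–C1', and Mn returns the catalyst. The closest known chemistry is the nickel/bis(oxazoline) enantioconvergent coupling of racemic 1-haloalkyl carboxylates, combined with Mn-driven reductive aryl iodide–alkyl chloride cross-electrophile coupling; no ring is formed. The 1R configuration is controlled by the ligand, helped by coordination of the ester carbonyl to nickel during radical capture and reductive elimination, and the ligand antipode is to be fixed in a scouting run by correlation with alcohol F3 of the fallback. The step needs enantioselectivity and cross-coupling over homo-coupling, the latter secured because the aryl iodide reacts by two-electron oxidative addition and the activated chloride by halogen abstraction. Radical cyclisation is not expected, since the prenyl alkene could only close a three- or four-membered ring and the tetrasubstituted alkene of the acyl group is reachable only through the disfavoured s-trans ester conformer at a fully substituted carbon. The ortho methoxymethoxy group at C1, buttressed by its peri neighbour at C8, is the main uncertainty.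

Step 10
Reactants: 16 (1R)-1-[1,4,5,8-tetrakis(methoxymethoxy)naphthalen-2-yl]-4-methylpent-3-en-1-yl 3,4-dimethylpent-3-enoate
Product: 17 (1R)-1-[1,4-bis(methoxymethoxy)-5,8-dioxo-5,8-dihydronaphthalen-2-yl]-4-methylpent-3-en-1-yl 3,4-dimethylpent-3-enoate (ring B quinone)
Conditions: (NH4)2Ce(NO3)6 (2.5 equiv), MeCN/H2O, 0 °C, short reaction time
Reagents that add atoms: water, O
Why: Oxidative dealkylation of a 1,4-dialkoxyarene to the p-quinone by (NH4)2Ce(NO3)6 (one-electron oxidation, ipso attack of water, loss of each acetal as formaldehyde and methanol) should fall on the unsubstituted ring B and not on the hindered ring A with its electron-withdrawing acyloxyalkyl group, as expected by analogy with 1'-acyloxy tetramethoxy congeners, while the alkenes, the ester and C1' are far harder to oxidise than the arene.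

Step 11
Reactants: 17 (1R)-1-[1,4-bis(methoxymethoxy)-5,8-dioxo-5,8-dihydronaphthalen-2-yl]-4-methylpent-3-en-1-yl 3,4-dimethylpent-3-enoate
Product: 18 (1R)-1-(5,8-dihydroxy-1,4-dioxo-1,4-dihydronaphthalen-2-yl)-4-methylpent-3-en-1-yl 3,4-dimethylpent-3-enoate (target)
Conditions: MgBr2·OEt2 (excess), Et2O/CH2Cl2, 0 °C → rt; pH 7 buffer
Reagents that add atoms: none
Why: Chelation-assisted Lewis-acid cleavage of aryl methoxymethyl ethers peri to a quinone carbonyl (Mg bridges the carbonyl and acetal oxygens, bromide removes the CH2OMe group) under aprotic conditions should spare the ester, the alkenes and C1', and the freed 1,4-dihydroxy-5,8-dione is the tautomer of the target naphthazarin.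

Compound list
1 | naphthazarin (5,8-dihydroxynaphthalene-1,4-dione) | O=C1C=CC(=O)c2c(O)ccc(O)c12 | starting material
2 | leuconaphthazarin as 5,8-dihydroxy-2,3-dihydronaphthalene-1,4-dione (tautomer of 1,4,5,8-tetrahydroxynaphthalene) | O=C1CCC(=O)c2c(O)ccc(O)c12 | intermediate
3 | 1,4,5,8-tetrakis(methoxymethoxy)naphthalene | COCOc1ccc(OCOC)c2c(OCOC)ccc(OCOC)c12 | intermediate
4 | 2-lithio-1,4,5,8-tetrakis(methoxymethoxy)naphthalene | COCOc1cc([Li])c(OCOC)c2c(OCOC)ccc(OCOC)c12 | intermediate (not isolated)
5 | 2-iodo-1,4,5,8-tetrakis(methoxymethoxy)naphthalene | COCOc1cc(I)c(OCOC)c2c(OCOC)ccc(OCOC)c12 | intermediate (key-step precursor)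
6 | 4-methylpent-3-en-1-ol | CC(C)=CCCO | starting material
7 | 4-methylpent-3-enal | CC(C)=CCC=O | intermediate
8 | 2-bromo-3-methylbut-2-ene | CC(C)=C(C)Br | starting material
9 | oxirane | C1CO1 | starting material
10 | (3-methylbut-2-en-2-yl)magnesium bromide | CC(C)=C(C)[Mg]Br | intermediate (not isolated)
11 | 3,4-dimethylpent-3-en-1-ol | OCCC(C)=C(C)C | intermediate
12 | 3,4-dimethylpent-3-enoic acid | OC(=O)CC(C)=C(C)C | intermediate
13 | sodium 3,4-dimethylpent-3-enoate | [Na+].[O-]C(=O)CC(C)=C(C)C | intermediate (not isolated)
14 | 3,4-dimethylpent-3-enoyl chloride | ClC(=O)CC(C)=C(C)C | intermediate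
15 | racemic 1-chloro-4-methylpent-3-en-1-yl 3,4-dimethylpent-3-enoate | CC(C)=CCC(Cl)OC(=O)CC(C)=C(C)C | intermediate (key-step precursor)
16 | (1R)-1-[1,4,5,8-tetrakis(methoxymethoxy)naphthalen-2-yl]-4-methylpent-3-en-1-yl 3,4-dimethylpent-3-enoate | CC(C)=CC[C@@H](OC(=O)CC(C)=C(C)C)c1cc(OCOC)c2c(OCOC)ccc(OCOC)c2c1OCOC | intermediate (key-step product)
17 | (1R)-1-[1,4-bis(methoxymethoxy)-5,8-dioxo-5,8-dihydronaphthalen-2-yl]-4-methylpent-3-en-1-yl 3,4-dimethylpent-3-enoate | CC(C)=CC[C@@H](OC(=O)CC(C)=C(C)C)c1cc(OCOC)c2C(=O)C=CC(=O)c2c1OCOC | intermediate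
18 | (1R)-1-(5,8-dihydroxy-1,4-dioxo-1,4-dihydronaphthalen-2-yl)-4-methylpent-3-en-1-yl 3,4-dimethylpent-3-enoate | CC(C)=CC[C@@H](OC(=O)CC(C)=C(C)C)C1=CC(=O)c2c(O)ccc(O)c2C1=O | target

Step count and risk
Total step count: 11. Longest linear sequence: 7 steps (steps 5, 6, 7, 8, 9, 10, 11).

Steps most likely to fail:

1. Step 9. The radical may be captured slowly by the crowded arylnickel species, which would show as hydrodeiodination of the arene and as reduction, dimerisation or HCl loss of the chloro ester. Enantioselectivity may also be poor, or be eroded by nickel insertion into the new naphthylmethyl C–O bond. The fallback sets out from 3 and 7 and returns at 16. Compound 3 is lithiated as in step 3 to 4, which adds to aldehyde 7 to give racemic 1-[1,4,5,8-tetrakis(methoxymethoxy)naphthalen-2-yl]-4-methylpent-3-en-1-ol F1. Dess–Martin oxidation gives 1-[1,4,5,8-tetrakis(methoxymethoxy)naphthalen-2-yl]-4-methylpent-3-en-1-one F2. Reduction with (+)-B-chlorodiisopinocampheylborane in THF at low temperature should, by the usual model for aryl alkyl ketones, give (1R)-1-[1,4,5,8-tetrakis(methoxymethoxy)naphthalen-2-yl]-4-methylpent-3-en-1-ol F3. Esterification of F3 with acid 12 (DCC, DMAP, CH2Cl2, 0 °C) gives 16.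

2. Step 8. The Lewis acid may trigger Prins-type attack of the acyloxycarbenium ion on the electron-rich alkenes, migration of the β,γ-alkene of the aldehyde into conjugation, or loss of HCl to a dienyl ester. The fallback sets out from 12 and returns at 16. Sodium salt 13 is treated with oxalyl bromide to give 3,4-dimethylpent-3-enoyl bromide F4, which should add to aldehyde 7 in CH2Cl2 at −30 °C without any Lewis acid to give racemic 1-bromo-4-methylpent-3-en-1-yl 3,4-dimethylpent-3-enoate F5. F5 replaces 15 under the nickel conditions of step 9 and gives 16.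

3. Step 11. The Lewis acid may ionise C1' with loss of the carboxylate, leading to racemisation or cyclisation onto the prenyl alkene, or the acetal cleavage may stall. The fallback sets out from 16, returns at 18 and installs the ester last. Methanolysis of 16 (K2CO3, MeOH, rt) gives the alcohol F3 named above. Oxidation with (NH4)2Ce(NO3)6 gives 2-[(1R)-1-hydroxy-4-methylpent-3-en-1-yl]-5,8-bis(methoxymethoxy)naphthalene-1,4-dione F6, possibly with its ring B quinone isomer 6-[(1R)-1-hydroxy-4-methylpent-3-en-1-yl]-5,8-bis(methoxymethoxy)naphthalene-1,4-dione F7. Dilute aqueous HCl in THF at 0 °C removes the acetals from both and gives 5,8-dihydroxy-2-[(1R)-1-hydroxy-4-methylpent-3-en-1-yl]naphthalene-1,4-dione F8. Esterification of the side-chain hydroxyl of F8 with acid 12 (DCC, DMAP, CH2Cl2, 0 °C), the chelated peri hydroxyls staying unreactive, gives 18.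

Further compounds
F1 | step 9 | racemic 1-[1,4,5,8-tetrakis(methoxymethoxy)naphthalen-2-yl]-4-methylpent-3-en-1-ol | CC(C)=CCC(O)c1cc(OCOC)c2c(OCOC)ccc(OCOC)c2c1OCOC
F2 | step 9 | 1-[1,4,5,8-tetrakis(methoxymethoxy)naphthalen-2-yl]-4-methylpent-3-en-1-one | CC(C)=CCC(=O)c1cc(OCOC)c2c(OCOC)ccc(OCOC)c2c1OCOC
F3 | step 9 | (1R)-1-[1,4,5,8-tetrakis(methoxymethoxy)naphthalen-2-yl]-4-methylpent-3-en-1-ol | CC(C)=CC[C@@H](O)c1cc(OCOC)c2c(OCOC)ccc(OCOC)c2c1OCOC
F4 | step 8 | 3,4-dimethylpent-3-enoyl bromide | BrC(=O)CC(C)=C(C)C
F5 | step 8 | racemic 1-bromo-4-methylpent-3-en-1-yl 3,4-dimethylpent-3-enoate | CC(C)=CCC(Br)OC(=O)CC(C)=C(C)C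
F6 | step 11 | 2-[(1R)-1-hydroxy-4-methylpent-3-en-1-yl]-5,8-bis(methoxymethoxy)naphthalene-1,4-dione | CC(C)=CC[C@@H](O)C1=CC(=O)c2c(OCOC)ccc(OCOC)c2C1=O
F7 | step 11 | 6-[(1R)-1-hydroxy-4-methylpent-3-en-1-yl]-5,8-bis(methoxymethoxy)naphthalene-1,4-dione | CC(C)=CC[C@@H](O)c1cc(OCOC)c2C(=O)C=CC(=O)c2c1OCOC
F8 | step 11 | 5,8-dihydroxy-2-[(1R)-1-hydroxy-4-methylpent-3-en-1-yl]naphthalene-1,4-dione | CC(C)=CC[C@@H](O)C1=CC(=O)c2c(O)ccc(O)c2C1=O
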